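Read the spring run, the dilute one, for what stands in solution once the flask stops moving. Target plus isomer of the product A give 78.8% at 10.0 s, 73.1% at 25.0 s and 68.3% at 60.0 s. The two run side by side, so I take them to exchange fast and to lose ground together to isomer of the product B, with unseen starting material riding along in a steady proportion.

| flask | solid substrate | remark | time |
|---|---|---|---|
| spring | 0.036 M | run made earlier |  |
| autumn | 0.48 M | run made earlier |  |
| north-west | 0.060 M |  | 2.0 min |
| west | 0.20 M |  | 2.0 min |
| south-east | 0.60 M |  | 2.0 min |

- spring (time / s: target / %, isomer of the product A / %): 10.0: 39.8, 39.0; 15.0: 38.4, 37.6; 25.0: 37.1, 36.0; 30.0: 36.2, 34.9; 40.0: 34.5, 33.2; 50.0: 35.1, 33.5; 60.0: 34.4, 33.9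
- autumn (time / s: target / %, isomer of the product A / %): 10.0: 18.3, 17.0; 15.0: 23.3, 21.4; 25.0: 28.4, 26.9; 40.0: 31.7, 29.6; 50.0: 32.1, 30.7; 60.0: 32.2, 30.1

(each reading ± 0.5 percentage points)

- share of target in all that became target or isomer of the product A or isomer of the product B for north-west, west, south-east, in this order
- the course of these numbers from the first flask to the last (rises all the way / hardly changes / falls all the way / rises, then falls / falls, then rises)

- as a solid, counted per litre of solution: solid substrate
- what may be going on: starting material <-> target; starting material <-> isomer of the product A; target <-> isomer of the product A; solid substrate <-> starting material; target <-> isomer of the product B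
- at the start none of the solid substrate is in solution
- "hardly changes" means that all values lie within two and a half points (for a concentration: within two and a half percent of the largest)

I bracket the asked share on spring's last reading. Crudely it lies between 34.4% (all the unseen is isomer B) and 50.4% (none is). From above: a drain slows as target falls, so a straight line back to zero is the least that was lost early. It gives 82.6% at the start, when no isomer B exists, so isomer B ends at 17.3% and the share at 40.2%. For the lower edge I have an estimate, not a proof: on these readings the excess over the last sum halves every 13.3 s; run back, that gives 86.0%, isomer B 20.6% and 38.7%. I carry this as the end share, target over target, isomer A and isomer B at rest, the number of thermodynamic control; it bears the scatter of the readings.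

That half-time, read in spring, is short against 2.0 min, so I expect north-west and west to be at rest by then and south-east to be near it. Autumn's last reading puts c(target) at 0.155 M. West at spring's percentage needs 0.0688 M, less than that, and south-east needs 0.206 M, more, so I expect solid to stay in south-east, with the ratios in solution near spring's. I commit to the end share at each point. The forecast gives 38% throughout, hardly changes, just under my lower estimate, on the ground that “Solution ratios are then fixed whatever the loading”.

The flasks give 39.2%, 39.2% and 39.6%, so the row hardly changes, and it lies inside my bracket. At 2.00 min south-east still holds 21.6% of its charge as solid substrate, north-west 0%.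

    starting material ⇌ target (K = 2.40, k = 0.470 s⁻¹)
    starting material ⇌ isomer of the product A (K = 2.30, k = 0.240 s⁻¹)
    target ⇌ isomer of the product A (k = 0.190 s⁻¹)
    solid substrate ⇌ starting material, rate k4*(cs4 - [starting material]) while solid is left; crystals form when [starting material] > cs4 (solubility = 0.0670 M, k = 1.10 s⁻¹)
    target ⇌ isomer of the product B (K = 0.600, k = 0.0180 s⁻¹)

Put the end share to use on south-east: its target, isomer A and isomer B sum to 67.2% of the charge, which makes 26.0% target, and the flask holds 26.6%.

(The readings were generated by integration from invented constants; scatter was added.)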